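**Analysis of the target**

Target 40 is a germacranolide, (1R,5S,6S,7R,8R,10R)-5-angeloyloxy-1,10-epoxy-6-hydroxy-3-oxogermacra-4(15),11(13)-dien-12,8-olide. It is a ten-membered carbocycle (C1–C10) with an α-methylene-γ-butyrolactone fused at C7/C8 (C11, C12, C13, ring oxygen on C8). Six stereocentres are present, four of them contiguous (C5–C8). Taking the C7–C11 bond as β, O8 is α (trans lactone), O6 is β (cis to C11) and the C5 angelate is α (trans to O6). The trans-epoxide is bonded α at C1 and β at C10, so its oxygen lies on the face of the former (E)-C1=C10 alkene that points across the ring towards C6. The sensitive groups are two exocyclic Michael acceptors (the lactone methylene, and the C3 enone whose allylic C5 ester can be lost by addition–elimination), the angelate (Z to E isomerisation, acyl shift to O6) and the trisubstituted epoxide (acid, transannular opening). The difficulty is to close a ten-membered ring with a defined E alkene next to four contiguous stereocentres, and then to order the oxidations around groups that tolerate neither acid nor base at the end. The feature on which the plan rests is that C1–C6 with C15, together with C9/C10/C14, form a p-menthane. With C6 as a carbonyl and C1=C10 as an E alkene, the array C6(=O)–C7–C8–C9–C10=C1 is the retron of an oxy-Cope rearrangement in which C8–C9 is made and C1–C6 is broken.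

**Retrosynthetic reasoning**

*C3 carbonyl and silyl ethers (40 ⇐ 39 ⇐ 38).* The enone is made last, because the α-methylene ketone with an allylic ester on C5 would not survive bases or nucleophiles. In diol 39 only the C3 hydroxyl is allylic, so an allylic oxidation tells it apart from the C6 hydroxyl without a protecting group. Both silyl ethers of 38 therefore come off together one step earlier.

*Epoxide (38 ⇐ 37).* The C1–O and C10–O bonds are cut back to the (E)-alkene of 37. The oxygen must go on the alkene face that looks towards C6 in the conformer left by the ring expansion, so simple outside attack on that conformer would give the wrong trans-epoxide. The oxygen transfer is therefore put under catalyst control (a chiral dioxirane whose intrinsic preference on trisubstituted E alkenes is the (R,R) epoxide), with a halohydrin route in reserve. It is placed after the acylation so that the epoxide is never heated.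

*Angelate (37 ⇐ 34 + 35).* The C5–O acyl bond is cut. O5 must be free while O6 is blocked, which is why C5 carries an oxidatively removable benzyl-type ether and C6 a silyl ether in 33.

*Lactone and its methylene (33 ⇐ 29 ⇐ 28).* The C11=C13 bond is cut back to the lactone enolate (Mannich reaction, then elimination), and the C12–O8 bond back to hydroxy ester 28. The C6 hydroxyl is silylated before O8 is unveiled, so that only the 8,12-lactone can form.

*C8 oxygen, C6 carbinol, C7 side chain (28 ⇐ 26 ⇐ 25 ⇐ 24 ⇐ 21 + 22).* The C8–O bond is traced to a C8–Si bond that is oxidised with retention. Silicon is used because a C8 alkoxy group would be β to the C6 carbonyl and its enolate and would be eliminated, whereas a silyl group is inert there. Silicon carries benzyl, not phenyl: a phenyl group can only be removed from silicon with electrophiles that would also attack the two alkenes, whereas benzyl leaves with fluoride. The C6–H bond comes from hydride addition to the ketone on the face away from C1=C10. The C7–C11 bond comes from alkylation of the C6 enolate with 22 on the outer face.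

*Ten-membered ring (21 ⇐ 18).* This is the central disconnection. The C8–C9 bond is cut and C1–C6 reconnected, which turns the cyclodecenone into the trans-1,2-dialkenylcyclohexanol 18. Nothing is gained by cutting elsewhere: this cut removes the medium ring, the E alkene and the C8 stereocentre in one operation and leaves a cyclohexane whose configurations can be set by ordinary six-ring rules. The forward reaction must run through the chair with both alkenyl groups equatorial.

*C5 oxygen after the carbinol (18 ⇐ 17 ⇐ 16 ⇐ 14).* The C5 ether is not taken back to an α-alkoxy ketone plus a vinyl nucleophile. An axial C5 oxygen would steer the nucleophile anti to itself and cis to the isopropenyl group, which gives the carbinol epimer that can only rearrange to a Z alkene. Instead the carbinol is made first, on an enone in which only the isopropenyl group directs. The C5 oxygen and the C4 methylene are then introduced together by an ene photo-oxygenation of the C4=C5 alkene of 14 (oxygen can only bond to C5, because C6 has no hydrogen) with dehydration to enone 16. The C5 configuration is set by hydride delivered from the tertiary hydroxyl, which gives the trans-diaxial diol 17.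

*Carbinol (14 ⇐ 7 + 11; 11 ⇐ 8 + 9).* The C6–C7 bond is cut to enone 7 and the (E)-silylvinyl metal derived from 11. The E geometry is fixed at the outset in distannane 8.

*Enone from the terpene (7 ⇐ 6 ⇐ 4 ⇐ 3 ⇐ 2 ⇐ 1).* The C6 carbonyl is moved back by a 1,3-oxidative transposition to tertiary allylic alcohol 6, and 6 to the epoxide 4 of cis-carveol. This puts the oxygen on the carbon next to the isopropenyl-bearing C1, which is the one position that 1 does not oxygenate by itself. The carbonyl of 1 becomes the C3 oxygen, cis to the isopropenyl group, where it locks the reactive chair of 18. The (R) enantiomer of carvone has the C1 configuration that the chair relays to C8.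

**Alternatives that were turned down**

Alternative 1: The epoxide is built first, in an acyclic fragment, by cutting C9–C10 and the O–C1 bond. Allylmagnesium bromide adds at low temperature to the C10 carbonyl of the (S)-α-chloro ketone A2 under Cornforth control, and the alkoxide displaces chloride at C1 to give the trans-epoxide A1. In its favour, both epoxide centres are fixed at the start by acyclic control, independent of any ring conformation. On this point it is stronger than the chosen route, whose epoxidation depends on a catalyst having to win against ring bias. Against it, A1 holds only C1–C3, C9, C10, C14 and the allyl carbons. The ten-membered ring, its closure and all of C5–C8 are still to come, and an acid- and Lewis-acid-labile trisubstituted epoxide has to be carried through a macrocyclisation and every later step. The chosen strategy offers instead the ring, the E alkene and C8 in one step from a six-membered ring.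

Alternative 2: The C6–C7 bond is cut and the ten-membered ring is derived from a thirteen-membered diallylic ether by [2,3]-Wittig contraction. A lithium amide (lithium 2,2,6,6-tetramethylpiperidide or lithium diisopropylamide, low temperature) lithiates C6 next to oxygen, and the shift forms C6–C7, cleaves O–C13 and gives carbinol A3 with the C6 hydroxyl and the C11=C13 methylene. In its favour, two contiguous centres and the exocyclic methylene arise together, and, like the chosen route, the medium ring is made from a different ring size and not by direct closure. Against it, a thirteen-membered ether must first be cyclised. Both carbons next to the ether oxygen are allylic, so the site of lithiation and the [2,3] versus [1,2] pathway are open, and the relative configuration at C6/C7 is set in a flexible macrocyclic transition state. A3 also still has the C4=C5 alkene, no C5 oxygen, a ketal at C3 and C12 as an alcohol, so a transposing allylic oxygenation, an oxidation and a lactonisation remain near sensitive groups. The chosen route has the C5 oxygen and the C4 methylene in place before the ring is expanded.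

Alternative 3: The lactone carbonyl is cut out as carbon monoxide (C11–C12 and O–C12). PdCl2, SnCl2 and PPh3 under CO carbonylate the C8 hydroxyl and add the alkoxycarbonyl group across a C7 ethynyl group, giving the α-methylene lactone A4 in one step. In its favour, it replaces four operations of the chosen route (alkylation, silicon oxidation, lactonisation, methylenation), so it is better in step economy for the lactone. Against it, it is an end-game tactic only. It presupposes the ten-membered ring, the E alkene and the C5–C8 centres with ethynyl and hydroxyl trans on C7/C8, and says nothing about how they are made. A4 already carries the C3 enone, which must then survive a phosphine and a Lewis acid. The chosen route makes the ring and the C8 centre together and pays for the lactone with standard steps.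

Key step: step 11

Remark: ring carbons carry their germacrane numbers (C1–C15) from the first step on. In the cyclohexanes "cis" and "trans" refer to the isopropenyl group on C1; in the ten-membered ring α/β refer to the ring drawn with the C7–C11 bond β.
Remark on the chemistry: the C3 stereocentre is a control element only; it disappears in the last step.

**Steps**

Step 1
Reactants: 1 (R)-(−)-carvone
Product: 2 (1R,5R)-cis-carveol
Conditions: NaBH4, CeCl3·7H2O, MeOH, 0 °C
Reagents that add atoms: none
Why: Luche reduction; 1,2-delivery of hydride along the axial direction gives the pseudo-equatorial alcohol cis to the isopropenyl group, which becomes the equatorial C3 oxygen.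

Step 2
Reactants: 2 (1R,5R)-cis-carveol
Product: 3 1-methyl-4-(prop-1-en-2-yl)-7-oxabicyclo[4.1.0]heptan-2-ol (hydroxyl; epoxide oxygen; isopropenyl all cis)
Conditions: VO(acac)2 (cat.), t-BuOOH, CH2Cl2, 0 °C → rt
Reagents that add atoms: tert-butyl hydroperoxide, CC(C)(C)OO
Why: Hydroxyl-directed epoxidation; the vanadium alkoxide delivers oxygen syn to the allylic hydroxyl (C4–C5 epoxide cis to the isopropenyl group) and leaves the isopropenyl alkene alone.

Step 3
Reactants: 3 the cis-epoxy alcohol
Product: 4 tert-butyldimethylsilyl ether of 3
Conditions: TBSCl, imidazole, DMF, rt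
Reagents that add atoms: tert-butyldimethylsilyl chloride, CC(C)(C)[Si](C)(C)Cl
Why: Standard silylation of a secondary alcohol; the epoxide is inert to imidazole.

Step 4
Reactants: 4 the epoxy silyl ether
Product: 6 6-(tert-butyldimethylsilyloxy)-1-methyl-4-(prop-1-en-2-yl)cyclohex-2-en-1-ol (hydroxyl; silyl ether; isopropenyl all cis), via hydroxy selenide 5 (not isolated)
Conditions: (PhSe)2, NaBH4, EtOH, 0 °C → reflux; then 30% H2O2, THF, 0 °C → rt
Reagents that add atoms: none
Why: Selenide opening of an epoxide followed by selenoxide syn-elimination; with the epoxide oxygen cis to the equatorial isopropenyl group the Fürst–Plattner diaxial opening falls on the secondary C5, and the selenoxide can only eliminate towards C6 because C4 has no hydrogen.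

Step 5
Reactants: 6 the tertiary allylic alcohol
Product: 7 (4R,6R)-4-(tert-butyldimethylsilyloxy)-3-methyl-6-(prop-1-en-2-yl)cyclohex-2-en-1-one
Conditions: pyridinium chlorochromate (C5H5NH[CrO3Cl]), NaOAc, CH2Cl2, rt
Reagents that add atoms: none
Why: Babler–Dauben oxidative transposition; the chromate ester of the tertiary alcohol shifts [3,3] to C6 and is oxidised there, and acetate buffering protects the α-isopropenyl centre, which is in any case the more stable cis-1,3 arrangement.

Step 6
Reactants: 8 (E)-1,2-bis(tributylstannyl)ethene; 9 benzylchlorodimethylsilane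
Product: 11 (E)-benzyldimethyl[2-(tributylstannyl)ethenyl]silane, via stannylvinyllithium 10 (not isolated)
Conditions: n-BuLi (1 equiv), THF, −78 °C; then 9, −78 °C → rt
Reagents that add atoms: none
Why: Tin–lithium exchange of one stannyl group with retention of the E geometry, then silylation of the vinyllithium.

Step 7
Reactants: 11 the stannyl vinylsilane; 7 the enone
Product: 14 1-[(E)-2-(benzyldimethylsilyl)ethenyl]-4-(tert-butyldimethylsilyloxy)-3-methyl-6-(prop-1-en-2-yl)cyclohex-2-en-1-ol (hydroxyl cis and silylvinyl trans to isopropenyl), via silylvinyllithium 12 (not isolated), via silylvinylcerium dichloride 13 (not isolated)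
Conditions: n-BuLi, THF, −78 °C; CeCl3 (anhydrous), −78 °C; then 7, −78 °C
Reagents that add atoms: none
Why: Tin–lithium exchange and 1,2-addition of the organocerium reagent (trivalent cerium suppresses enolisation of the doubly activated C1–H); the nucleophile should enter from the face opposite the isopropenyl and silyloxy groups, as in additions to 6-alkenylcyclohex-2-enones, giving the trans-dialkenyl carbinol, and a minor cis isomer would be removed here.

Step 8
Reactants: 14 the dienol
Product: 16 2-[(E)-2-(benzyldimethylsilyl)ethenyl]-5-(tert-butyldimethylsilyloxy)-2-hydroxy-6-methylidene-3-(prop-1-en-2-yl)cyclohexan-1-one, via allylic hydroperoxide 15 (not isolated)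
Conditions: O2, tetraphenylporphyrin (cat.), hν, CH2Cl2, 0 °C; then Ac2O, pyridine, DMAP (cat.), 0 °C → rt
Reagents that add atoms: dioxygen, O=O
Why: Schenck ene reaction followed by acetylation–elimination of the secondary hydroperoxide; oxygen can bond only to C5 (C6 has no hydrogen), the hydrogen is taken from the C15 methyl and not from the silyloxy-bearing C3, and the trisubstituted alkene reacts far faster than the isopropenyl and vinylsilane groups, so the C5 ketone and the C4 methylene appear together.

Step 9
Reactants: 16 the α-hydroxy enone
Product: 17 1-[(E)-2-(benzyldimethylsilyl)ethenyl]-4-(tert-butyldimethylsilyloxy)-3-methylidene-6-(prop-1-en-2-yl)cyclohexane-1,2-diol (C5 hydroxyl trans to C6 hydroxyl)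
Conditions: Me4NBH(OAc)3, MeCN/AcOH, −30 → −20 °C
Reagents that add atoms: none
Why: Hydroxyl-directed (Evans–Saksena) reduction; the axial tertiary hydroxyl binds boron and delivers hydride to the same face of the C5 carbonyl, which sets the trans-diaxial diol (C5 oxygen trans to the isopropenyl group) and avoids 1,4-reduction.

Step 10
Reactants: 17 the trans-diol
Product: 18 trans-2-isopropenyl-1-[(E)-2-(benzyldimethylsilyl)vinyl]cyclohexanol with C3 OTBS (cis to isopropenyl) and C4 methylene and C5 OPMB (trans to isopropenyl)
Conditions: NaH (1.1 equiv), PMBCl, Bu4NI, THF, 0 °C → rt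
Reagents that add atoms: 4-methoxybenzyl chloride, COc1ccc(CCl)cc1
Why: Williamson etherification; the secondary allylic hydroxyl is alkylated in preference to the tertiary one, and a sodium alkoxide without crown ether does not rearrange at this temperature.

Step 11
Reactants: 18 the dialkenylcyclohexanol
Product: 21 8α-(benzyldimethylsilyl)-3β-(tert-butyldimethylsilyloxy)-5α-(4-methoxybenzyloxy)-10-methyl-4-methylidene-(E)-cyclodec-1(10)-en-6-one, via potassium alkoxide 19 (not isolated), via potassium enolate 20 (not isolated)
Conditions: KH, 18-crown-6, THF, 0 °C → rt; then AcOH, THF, −78 °C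
Reagents that add atoms: none
Why: KH deprotonates the tertiary alcohol and the crown ether separates the ion pair; in alkoxide 19 the donor oxygen weakens C1–C6 and accelerates the [3,3] shift, an anionic oxy-Cope rearrangement whose closest precedent is the expansion of trans-1,2-dialkenylcyclohexanols to (E)-cyclodec-5-enones. The ten-membered ring is closed by ring expansion, not by cyclisation: C8 and C9 join inside a six-membered chair transition state while C1–C6 breaks. The cyclohexane chair with isopropenyl, silylvinyl and the C3 silyl ether equatorial (alkoxide and C5 ether axial) is the only low-energy conformer and maps directly onto the chair array C9=C10–C1···C6–C7=C8 with both ring bonds equatorial. The equatorial C2 gives the (E)-C1=C10 alkene, and the (E)-silyl group sits equatorial on C8, so the C1 and C6 configurations are relayed to the new C8 stereocentre; a boat would give the Z alkene and is higher in energy. The competing alkoxide-accelerated shift through C15=C4–C5–C6–C7=C8 needs the vinyl group gauche to C4, that is axial, and is closed in this conformer. The enolate 20 is regiodefined (C6=C7) and is protonated cold before it can equilibrate towards C5. The β-silyl group cannot be eliminated, as a C8 alkoxy group would be.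

Step 12
Reactants: 21 the cyclodecenone; 22 tert-butyl bromoacetate
Product: 24 tert-butyl ester of the C7-acetic acid of 21 (side chain β and trans to the C8 silyl group), via lithium enolate 23 (not isolated)
Conditions: LiN(SiMe3)2, THF, −78 °C; then 22, DMPU, −78 → −40 °C
Reagents that add atoms: none
Why: Kinetic enolate alkylation; the bulky amide removes a proton from the C7 methylene and not the hindered, alkoxy-bearing C5 methine, the extended C5–C6–C7–C8 arrangement gives the same (E)-enolate as the rearrangement, and the electrophile adds to its outer face (the inner face is covered by C9), which places C11 β.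

Step 13
Reactants: 24 the keto ester
Product: 25 6β-hydroxy ester (6S)
Conditions: NaBH4, MeOH/THF, −20 °C
Reagents that add atoms: none
Why: Borohydride reduction by outside attack, on the carbonyl face turned away from the transannular C1=C10 alkene, gives the C6 hydroxyl β (trans to the C5 ether, the Felkin–Anh sense as well); the tert-butyl ester resists lactonisation.

Step 14
Reactants: 25 the hydroxy ester
Product: 26 3,6-bis(tert-butyldimethylsilyl) ether
Conditions: TBSOTf, 2,6-lutidine, CH2Cl2, −78 → 0 °C
Reagents that add atoms: tert-butyldimethylsilyl trifluoromethanesulfonate, CC(C)(C)[Si](C)(C)OS(=O)(=O)C(F)(F)F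
Why: Silyl triflate silylation of a hindered secondary alcohol without forming an alkoxide, so that O6 cannot lactonise or later compete with O8.

Step 15
Reactants: 26 the bis-silyl ether
Product: 28 8α-hydroxy ester, via fluorosilane 27 (not isolated)
Conditions: Bu4NF (2.2 equiv), THF, 0 °C, 15 min; then KHCO3, 30% H2O2, MeOH, rt
Reagents that add atoms: hydrogen peroxide, OO
Why: Tamao–Fleming oxidation of a benzyldimethylsilyl group; fluoride expels benzyl as toluene within minutes, the fluorosilane is oxidised by peroxide with migration of C8 from silicon to oxygen with retention, no electrophile touches the alkenes, and the short cold contact should spare the two hindered silyl ethers.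

Step 16
Reactants: 28 the hydroxy ester
Product: 29 trans-fused 8,12-lactone (H7 α; H8 β)
Conditions: KOt-Bu (0.2 equiv), THF, 0 °C
Reagents that add atoms: none
Why: Alkoxide-catalysed lactonisation (5-exo-trig acyl substitution) with loss of tert-butoxide; O8 and the side chain are gauche on the ring and O6 is blocked.

Step 17
Reactants: 29 the lactone
Product: 33 α-methylene lactone, via lactone lithium enolate 30 (not isolated), via Mannich base 31 (not isolated), via trimethylammonium iodide 32 (not isolated)
Conditions: LiN(SiMe3)2, THF, −78 °C; Me2N=CH2+ I−, −78 → 0 °C; then MeI, MeOH, rt; then aq. NaHCO3, CH2Cl2, rt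
Reagents that add atoms: N,N-dimethylmethyleneiminium iodide, C[N+](C)=C.[I-]
Why: Eschenmoser methylenation: Mannich reaction of the lactone enolate, quaternisation and base-induced elimination; C7 is not acidic and keeps its configuration.

Step 18
Reactants: 33 the α-methylene lactone
Product: 34 5α-alcohol
Conditions: DDQ, CH2Cl2/pH 7 buffer, 0 °C
Reagents that add atoms: none
Why: Oxidative cleavage of the 4-methoxybenzyl ether through its benzylic cation; the alkenes and silyl ethers are not affected under buffered conditions.

Step 19
Reactants: 34 the C5 alcohol; 35 angelic acid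
Product: 37 5α-angelate, via mixed anhydride 36 (not isolated)
Conditions: 35, 2,4,6-Cl3C6H2COCl, Et3N, toluene, rt; then 34, toluene, 80 °C
Reagents that add atoms: none
Why: Yamaguchi-type esterification through the mixed anhydride without a nucleophilic catalyst, the conditions that avoid Z to E isomerisation of the angelate; O6 is silylated, so only O5 reacts.

Step 20
Reactants: 37 the angelate
Product: 38 (1R,10R)-epoxide
Conditions: 1,2:4,5-di-O-isopropylidene-β-D-erythro-hexo-2,3-diulo-2,6-pyranose (30 mol%), KHSO5 (as 2KHSO5·KHSO4·K2SO4), K2CO3, Bu4NHSO4, MeCN/CH2(OMe)2/aq. Na2B4O7 buffer, 0 °C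
Reagents that add atoms: potassium peroxymonosulfate, [K+].[O-]S(=O)(=O)OO
Why: Shi epoxidation; the fructose-derived dioxirane prefers the face of trisubstituted E alkenes that gives the (R,R) epoxide, which is the target configuration; the alkene can turn through the ring to present that face, and the flanked C4 methylene and the two electron-poor alkenes are much less reactive.

Step 21
Reactants: 38 the epoxide
Product: 39 3β,6β-diol
Conditions: HF·pyridine, pyridine, THF, 0 °C → rt
Reagents that add atoms: none
Why: Buffered fluoride desilylation under non-basic conditions, so that no alkoxide is formed next to the angelate; trisubstituted macrocyclic epoxides are known to survive this reagent.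

Step 22
Reactants: 39 the diol
Product: 40 target, (1R,5S,6S,7R,8R,10R)-5-angeloyloxy-1,10-epoxy-6-hydroxy-3-oxogermacra-4(15),11(13)-dien-12,8-olide
Conditions: MnO2 (activated), CH2Cl2, rt
Reagents that add atoms: none
Why: Chemoselective oxidation of the allylic C3 alcohol; the C6 alcohol is not allylic and stays, and the neutral conditions suit the epoxide, the angelate and both methylene groups.

**Compound list**

1 | (R)-(−)-carvone | CC1=CC[C@H](CC1=O)C(C)=C | starting material
2 | (1R,5R)-cis-carveol | C=C(C)[C@H]1C[C@@H](O)C(C)=CC1 | intermediate
3 | 1-methyl-4-(prop-1-en-2-yl)-7-oxabicyclo[4.1.0]heptan-2-ol, all-cis | C=C(C)[C@H]1C[C@@H](O)[C@@]2(C)O[C@H]2C1 | intermediate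
4 | tert-butyldimethylsilyl ether of 3 | C=C(C)[C@H]1C[C@@H](O[Si](C)(C)C(C)(C)C)[C@@]2(C)O[C@H]2C1 | intermediate
5 | hydroxy selenide (C5 SePh trans to C4 OH) | C=C(C)[C@H]1C[C@@H](O[Si](C)(C)C(C)(C)C)[C@@](C)(O)[C@H]([Se]c2ccccc2)C1 | intermediate (not isolated)
6 | 6-(tert-butyldimethylsilyloxy)-1-methyl-4-(prop-1-en-2-yl)cyclohex-2-en-1-ol, all-cis | C=C(C)[C@H]1C[C@@H](O[Si](C)(C)C(C)(C)C)[C@@](C)(O)C=C1 | intermediate
7 | (4R,6R)-4-(tert-butyldimethylsilyloxy)-3-methyl-6-(prop-1-en-2-yl)cyclohex-2-en-1-one | C=C(C)[C@H]1C[C@@H](O[Si](C)(C)C(C)(C)C)C(C)=CC1=O | intermediate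
8 | (E)-1,2-bis(tributylstannyl)ethene | CCCC[Sn](CCCC)(CCCC)/C=C/[Sn](CCCC)(CCCC)CCCC | starting material
9 | benzylchlorodimethylsilane | C[Si](C)(Cl)Cc1ccccc1 | starting material
10 | (E)-2-(tributylstannyl)vinyllithium | [Li]/C=C/[Sn](CCCC)(CCCC)CCCC | intermediate (not isolated)
11 | (E)-benzyldimethyl[2-(tributylstannyl)ethenyl]silane | CCCC[Sn](CCCC)(CCCC)/C=C/[Si](C)(C)Cc1ccccc1 | intermediate
12 | (E)-2-(benzyldimethylsilyl)vinyllithium | [Li]/C=C/[Si](C)(C)Cc1ccccc1 | intermediate (not isolated)
13 | dichloro[(E)-2-(benzyldimethylsilyl)ethenyl]cerium | Cl[Ce](Cl)/C=C/[Si](C)(C)Cc1ccccc1 | intermediate (not isolated)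
14 | 1,2-adduct, hydroxyl cis and silylvinyl trans to isopropenyl | C=C(C)[C@H]1C[C@@H](O[Si](C)(C)C(C)(C)C)C(C)=C[C@]1(O)/C=C/[Si](C)(C)Cc1ccccc1 | intermediate
15 | C5 hydroperoxide with C4 methylene (C5 configuration not relevant, drawn syn to the C6 hydroxyl) | C=C(C)[C@H]1C[C@@H](O[Si](C)(C)C(C)(C)C)C(=C)[C@@H](OO)[C@]1(O)/C=C/[Si](C)(C)Cc1ccccc1 | intermediate (not isolated)
16 | α-hydroxy enone (C5 ketone, C4 methylene) | C=C(C)[C@H]1C[C@@H](O[Si](C)(C)C(C)(C)C)C(=C)C(=O)[C@]1(O)/C=C/[Si](C)(C)Cc1ccccc1 | intermediate
17 | trans-diaxial C5,C6-diol | C=C(C)[C@H]1C[C@@H](O[Si](C)(C)C(C)(C)C)C(=C)[C@H](O)[C@]1(O)/C=C/[Si](C)(C)Cc1ccccc1 | intermediate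
18 | oxy-Cope precursor: trans-2-isopropenyl-1-[(E)-2-(benzyldimethylsilyl)vinyl]cyclohexanol, C3 OTBS, C4 methylene, C5 OPMB | C=C(C)[C@H]1C[C@@H](O[Si](C)(C)C(C)(C)C)C(=C)[C@H](OCc2ccc(OC)cc2)[C@]1(O)/C=C/[Si](C)(C)Cc1ccccc1 | intermediate
19 | potassium alkoxide of 18 | C=C(C)[C@H]1C[C@@H](O[Si](C)(C)C(C)(C)C)C(=C)[C@H](OCc2ccc(OC)cc2)[C@]1([O-])/C=C/[Si](C)(C)Cc1ccccc1.[K+] | intermediate (not isolated)
20 | potassium (E)-enolate (C6=C7) of 21 | [K+].[O-]/C1=C\[C@H]([Si](C)(C)Cc2ccccc2)C/C(C)=C/C[C@@H](O[Si](C)(C)C(C)(C)C)C(=C)[C@@H]1OCc3ccc(OC)cc3 | intermediate (not isolated)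
21 | 8α-(benzyldimethylsilyl)-3β-OTBS-5α-OPMB-10-methyl-4-methylidene-(E)-cyclodec-1(10)-en-6-one | C[Si](C)(Cc1ccccc1)[C@@H]2C/C(C)=C/C[C@@H](O[Si](C)(C)C(C)(C)C)C(=C)[C@H](OCc3ccc(OC)cc3)C(=O)C2 | intermediate
22 | tert-butyl bromoacetate | CC(C)(C)OC(=O)CBr | starting material
23 | lithium (E)-enolate (C6=C7) of 21 | [Li+].[O-]/C1=C\[C@H]([Si](C)(C)Cc2ccccc2)C/C(C)=C/C[C@@H](O[Si](C)(C)C(C)(C)C)C(=C)[C@@H]1OCc3ccc(OC)cc3 | intermediate (not isolated)
24 | C7β-(tert-butoxycarbonylmethyl) ketone | C[Si](C)(Cc1ccccc1)[C@@H]2C/C(C)=C/C[C@@H](O[Si](C)(C)C(C)(C)C)C(=C)[C@H](OCc3ccc(OC)cc3)C(=O)[C@H]2CC(=O)OC(C)(C)C | intermediate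
25 | 6β-hydroxy ester | C[Si](C)(Cc1ccccc1)[C@@H]2C/C(C)=C/C[C@@H](O[Si](C)(C)C(C)(C)C)C(=C)[C@H](OCc3ccc(OC)cc3)[C@@H](O)[C@H]2CC(=O)OC(C)(C)C | intermediate
26 | 3,6-bis(TBS) ether ester | C[Si](C)(Cc1ccccc1)[C@@H]2C/C(C)=C/C[C@@H](O[Si](C)(C)C(C)(C)C)C(=C)[C@H](OCc3ccc(OC)cc3)[C@@H](O[Si](C)(C)C(C)(C)C)[C@H]2CC(=O)OC(C)(C)C | intermediate
27 | C8 fluorodimethylsilane | C[Si](C)(F)[C@@H]2C/C(C)=C/C[C@@H](O[Si](C)(C)C(C)(C)C)C(=C)[C@H](OCc3ccc(OC)cc3)[C@@H](O[Si](C)(C)C(C)(C)C)[C@H]2CC(=O)OC(C)(C)C | intermediate (not isolated)
28 | 8α-hydroxy ester | O[C@@H]2C/C(C)=C/C[C@@H](O[Si](C)(C)C(C)(C)C)C(=C)[C@H](OCc3ccc(OC)cc3)[C@@H](O[Si](C)(C)C(C)(C)C)[C@H]2CC(=O)OC(C)(C)C | intermediate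
29 | trans-fused 8,12-lactone | C1C(=O)O[C@@H]2C/C(C)=C/C[C@@H](O[Si](C)(C)C(C)(C)C)C(=C)[C@H](OCc3ccc(OC)cc3)[C@@H](O[Si](C)(C)C(C)(C)C)[C@@H]12 | intermediate
30 | lithium enolate of lactone 29 | [Li+].C1=C([O-])O[C@@H]2C/C(C)=C/C[C@@H](O[Si](C)(C)C(C)(C)C)C(=C)[C@H](OCc3ccc(OC)cc3)[C@@H](O[Si](C)(C)C(C)(C)C)[C@@H]12 | intermediate (not isolated)
31 | C11 (dimethylamino)methyl lactone (C11 configuration not relevant) | CN(C)CC1C(=O)O[C@@H]2C/C(C)=C/C[C@@H](O[Si](C)(C)C(C)(C)C)C(=C)[C@H](OCc3ccc(OC)cc3)[C@@H](O[Si](C)(C)C(C)(C)C)[C@@H]12 | intermediate (not isolated)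
32 | trimethylammonium iodide of 31 | C[N+](C)(C)CC1C(=O)O[C@@H]2C/C(C)=C/C[C@@H](O[Si](C)(C)C(C)(C)C)C(=C)[C@H](OCc3ccc(OC)cc3)[C@@H](O[Si](C)(C)C(C)(C)C)[C@@H]12.[I-] | intermediate (not isolated)
33 | α-methylene lactone, C5 OPMB | C=C1C(=O)O[C@@H]2C/C(C)=C/C[C@@H](O[Si](C)(C)C(C)(C)C)C(=C)[C@H](OCc3ccc(OC)cc3)[C@@H](O[Si](C)(C)C(C)(C)C)[C@@H]12 | intermediate
34 | 5α-alcohol | C=C1C(=O)O[C@@H]2C/C(C)=C/C[C@@H](O[Si](C)(C)C(C)(C)C)C(=C)[C@H](O)[C@@H](O[Si](C)(C)C(C)(C)C)[C@@H]12 | intermediate
35 | angelic acid | C/C=C(/C)C(=O)O | starting material
36 | angelic 2,4,6-trichlorobenzoic anhydride | C/C=C(/C)C(=O)OC(=O)c1c(Cl)cc(Cl)cc1Cl | intermediate (not isolated)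
37 | 5α-angelate | C=C1C(=O)O[C@@H]2C/C(C)=C/C[C@@H](O[Si](C)(C)C(C)(C)C)C(=C)[C@H](OC(=O)/C(C)=C\C)[C@@H](O[Si](C)(C)C(C)(C)C)[C@@H]12 | intermediate
38 | (1R,10R)-epoxide, 3,6-bis(TBS) ether | C=C1C(=O)O[C@@H]2C[C@@]3(C)O[C@@H]3C[C@@H](O[Si](C)(C)C(C)(C)C)C(=C)[C@H](OC(=O)/C(C)=C\C)[C@@H](O[Si](C)(C)C(C)(C)C)[C@@H]12 | intermediate
39 | epoxy 3β,6β-diol | C=C1C(=O)O[C@@H]2C[C@@]3(C)O[C@@H]3C[C@@H](O)C(=C)[C@H](OC(=O)/C(C)=C\C)[C@@H](O)[C@@H]12 | intermediate
40 | CNP0348992.3 | C=C1C(=O)O[C@@H]2C[C@@]3(C)O[C@@H]3CC(=O)C(=C)[C@H](OC(=O)/C(C)=C\C)[C@@H](O)[C@@H]12 | target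

**Step count and least certain steps**

Total: 22 steps. Longest linear sequence: 21 steps (steps 1–5 and 7–22, from 1); step 6 is a one-step side branch.

Step 11 (key step). The most likely failure is that the free enolate does not stay as formed: proton transfer towards C5 would epimerise that centre or pull the C4 methylene into conjugation, and the enolate oxygen could attack the neighbouring silicon and expel benzyl. A slow rearrangement would also give time for fragmentation of the alkoxide. Fallback without any anion: 18 is silylated on the tertiary oxygen (TMSCl, imidazole) to the trimethylsilyl ether F1 and heated (o-dichlorobenzene, about 190 °C), the known neutral oxy-Cope of 1,2-dialkenylcyclohexanol derivatives through the same chair. This gives the trimethylsilyl enol ether F2, which is hydrolysed with aqueous citric acid in THF and returns to the route at 21.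

Step 12. Deprotonation may not be selective for C7; removal of the C5 proton would lead to loss of the C5 configuration and to alkylation on the wrong side. The lithium enolate may also be alkylated with poor facial selectivity if it is not the E isomer. Fallback: the alkylation is joined to the rearrangement. Starting from 18, the enolate 20, whose position and geometry are fixed by the [3,3] shift, is treated in the same flask at −78 °C with 22 and gives 24 directly; no new compound is made (F0).

Step 15. Fluoride may remove one or both silyl ethers before the hindered secondary C8 silicon has lost its benzyl group, which would free O6 or O3 too early. Fallback that no longer depends on their survival: alcohol 25 is treated with an excess of Bu4NF and then with H2O2/KHCO3, which oxidises the C–Si bond and cleaves the C3 silyl ether, giving the triol ester F3. KOt-Bu (catalytic) closes the lactone through O8, which lies gauche to the side chain while O6 points away from it in the chair-derived ring conformer, giving the dihydroxy lactone F4. TBSOTf/2,6-lutidine then silylates O3 and O6 and returns to the route at 29.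

Step 20. The risk is poor facial selectivity. The oxygen must reach the alkene face that points into the ring in the conformer left by step 11; if the ring does not turn the alkene, the catalyst is mismatched and the 1,10-diastereomeric epoxide or no reaction results. Fallback by the halohydrin route, which puts oxygen on the face opposite to the one the electrophile attacks: 37 with N-bromosuccinimide in aqueous 1,2-dimethoxyethane gives the bromohydrin F5 (bromonium ion on the outer face, water anti at the tertiary C10). DBU in CH2Cl2 closes the epoxide with inversion at C1 and returns to the route at 38.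

Step 21. Hydrogen fluoride may open the epoxide (fluorohydrin or transannular attack), and once O6 is free the angelate may migrate to it. Fallback by changing the order: the silyl ethers are removed before the epoxide exists. 37 with HF·pyridine gives the diene diol F6, which is epoxidised under the conditions of step 20 and returns to the route at 39, ready for step 22.

**Further compounds**

F1 | step 11 | trimethylsilyl ether of 18 | C=C(C)[C@H]1C[C@@H](O[Si](C)(C)C(C)(C)C)C(=C)[C@H](OCc2ccc(OC)cc2)[C@]1(O[Si](C)(C)C)/C=C/[Si](C)(C)Cc1ccccc1
F2 | step 11 | trimethylsilyl enol ether of 21 | C[Si](C)(C)O/C1=C\[C@H]([Si](C)(C)Cc2ccccc2)C/C(C)=C/C[C@@H](O[Si](C)(C)C(C)(C)C)C(=C)[C@@H]1OCc3ccc(OC)cc3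
F0 | step 12 | none | none
F3 | step 15 | 3β,6β,8α-triol tert-butyl ester | O[C@@H]2C/C(C)=C/C[C@@H](O)C(=C)[C@H](OCc3ccc(OC)cc3)[C@@H](O)[C@H]2CC(=O)OC(C)(C)C
F4 | step 15 | 3β,6β-dihydroxy 8,12-lactone | C1C(=O)O[C@@H]2C/C(C)=C/C[C@@H](O)C(=C)[C@H](OCc3ccc(OC)cc3)[C@@H](O)[C@@H]12
F5 | step 20 | 1-bromo-10-hydroxy bromohydrin of 37 | C=C1C(=O)O[C@@H]2C[C@@](C)(O)[C@@H](Br)C[C@@H](O[Si](C)(C)C(C)(C)C)C(=C)[C@H](OC(=O)/C(C)=C\C)[C@@H](O[Si](C)(C)C(C)(C)C)[C@@H]12
F6 | step 21 | 3β,6β-diol of angelate 37 | C=C1C(=O)O[C@@H]2C/C(C)=C/C[C@@H](O)C(=C)[C@H](OC(=O)/C(C)=C\C)[C@@H](O)[C@@H]12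
A1 | alternative 1 | trans-2-allyl-2-methyl-3-[2-(tert-butyldiphenylsilyloxy)ethyl]oxirane | C=CC[C@@]1(C)O[C@@H]1CCO[Si](c1ccccc1)(c1ccccc1)C(C)(C)C
A2 | alternative 1 | (S)-5-(tert-butyldiphenylsilyloxy)-3-chloropentan-2-one | CC(=O)[C@@H](Cl)CCO[Si](c1ccccc1)(c1ccccc1)C(C)(C)C
A3 | alternative 2 | germacra-1(10),4-diene carbinol with C6 hydroxyl and C7 2-propenyl unit | CC[Si](CC)(CC)O[C@@H]1C/C(C)=C/CC2(OCCO2)/C(C)=C/[C@@H](O)[C@H]1C(=C)CO[Si](CC)(CC)CC
A4 | alternative 3 | trans-fused α-methylene lactone on the ten-membered enone | O=C3O[C@@H]1C/C(C)=C/CC(=O)C(=C)[C@H](OCc2ccc(OC)cc2)[C@@H](O[Si](C)(C)C(C)(C)C)[C@H]1C3=C
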